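Atom numbers used below: five-membered ring C1(Me, quaternary)–C2(OAc)–C3H2–C4(OH)(iPr)–C5(H); seven-membered ring C5–C6(OAr)–C7=C8(Me)–C9(=O)–C10H2–C1.
Retrosynthesis: remove the phenol acetate, then cut C7=C8 (olefin metathesis) to a C6 vinyl carbinol ester and a C9 isopropenyl ketone; then C6–C7 (vinyl to aldehyde), C8–C9 (isopropenyl to Weinreb amide), C2–H, C4–O, C4–iPr, and last C1–C10 and C5–C6 (enolate alkylation and conjugate addition on a cyclopentenone).
Forward: the five-membered ring is bought as (S)-4-silyloxycyclopentenone and is given all five stereocenters; the seven-membered ring is closed last by joining C7 to C8.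
Enabling feature: C7=C8 lies between the C6 allylic oxygen and the C9 carbonyl, and its two olefin partners hang trans on the adjacent ring atoms C5 and C1, which preorganises a 1,8-diene for seven-ring closure with a ring-enforced Z olefin.
Stereochemistry: the bought C4 silyloxy center directs vinyl to C5 and the alkylation at C1 in one three-component event and is then erased; C4 returns by epoxidation anti to the C5 vinyl group, C2 by hydroxyl-directed hydride delivery from the C4 hydroxyl, C6 by chelation-controlled vinylation through the C4 alkoxide.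
Helpers: the silyloxy group (relay, removed in step 4), the Weinreb amide (acyl handle, used in step 9) and the phenol acetate (removed in step 15).

Key step: step 14

Step 1
Reactants: 1 (S)-4-(tert-butyldimethylsilyloxy)cyclopent-2-en-1-one
Product: 2 (S)-4-(tert-butyldimethylsilyloxy)-2-iodocyclopent-2-en-1-one
Conditions: I2, pyridine, CH2Cl2, 0 °C to rt
Reagents that add atoms: iodine, II
Why: α-Iodination of the enone by conjugate addition of pyridine, iodination of the enolate and loss of pyridine (addition–elimination of the Baylis–Hillman type) should give the 2-iodoenone without touching the C4 stereocenter.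

Step 2
Reactants: 2 (S)-4-(tert-butyldimethylsilyloxy)-2-iodocyclopent-2-en-1-one
Product: 3 (S)-4-(tert-butyldimethylsilyloxy)-2-methylcyclopent-2-en-1-one
Conditions: Me2Zn, PdCl2(dppf) (cat.), THF, 0 °C to rt
Reagents that add atoms: dimethylzinc, C[Zn]C
Why: Negishi cross-coupling of the alkenyl iodide under zerovalent palladium catalysis should install the future C1 methyl group under neutral conditions that leave the β-silyloxy group in place.

Step 3
Reactants: 3 (S)-4-(tert-butyldimethylsilyloxy)-2-methylcyclopent-2-en-1-one; 4 2-bromo-N-methoxy-N-methylacetamide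
Product: 6 2-[(1S,2S,3S)-3-(tert-butyldimethylsilyloxy)-2-ethenyl-1-methyl-5-oxocyclopentyl]-N-methoxy-N-methylacetamide, via bromomagnesium enolate 5 (not isolated)
Conditions: CH2=CHMgBr, CuBr·SMe2 (cat.), THF, −78 °C; then 4, HMPA, −78 to −20 °C
Reagents that add atoms: vinylmagnesium bromide, C=C[Mg]Br
Why: Copper-catalysed conjugate addition of the vinyl Grignard reagent should occur anti to the C4 silyloxy group and the tetrasubstituted enolate is then C-alkylated by the reactive α-bromo amide anti to the new C5 vinyl group (three-component coupling by conjugate addition and enolate alkylation), so that C5 and the quaternary C1 are set in one operation.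

Step 4
Reactants: 6 2-[(1S,2S,3S)-3-(tert-butyldimethylsilyloxy)-2-ethenyl-1-methyl-5-oxocyclopentyl]-N-methoxy-N-methylacetamide
Product: 7 2-[(1S,2R)-2-ethenyl-1-methyl-5-oxocyclopent-3-en-1-yl]-N-methoxy-N-methylacetamide
Conditions: TsOH·H2O (cat.), toluene, 50 °C
Reagents that add atoms: none
Why: Acid-catalysed β-elimination of the silyloxy group through the enol, which can only form toward C3, should give the conjugated cyclopentenone and erase the relay stereocenter at C4, while acid instead of amine base avoids deprotonation at the doubly allylic C5.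

Step 5
Reactants: 7 2-[(1S,2R)-2-ethenyl-1-methyl-5-oxocyclopent-3-en-1-yl]-N-methoxy-N-methylacetamide
Product: 9 2-[(1S,2R)-2-ethenyl-1-methyl-5-oxo-3-(propan-2-yl)cyclopent-3-en-1-yl]-N-methoxy-N-methylacetamide, via trimethylsilyl enol ether 8 (not isolated)
Conditions: iPrMgCl, CuBr·SMe2 (cat.), TMSCl, THF, −78 °C; then Pd(OAc)2, MeCN, rt
Reagents that add atoms: isopropylmagnesium chloride, CC(C)[Mg]Cl
Why: Copper-catalysed conjugate addition of the isopropyl Grignard reagent with in situ silylation gives the silyl enol ether, and Saegusa–Ito oxidation with divalent palladium should restore the enone, now carrying the isopropyl group at C4, so that the transient C4 stereocenter does not matter.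

Step 6
Reactants: 9 2-[(1S,2R)-2-ethenyl-1-methyl-5-oxo-3-(propan-2-yl)cyclopent-3-en-1-yl]-N-methoxy-N-methylacetamide
Product: 10 2-[(1R,2S,3S,5R)-2-ethenyl-3-methyl-4-oxo-1-(propan-2-yl)-6-oxabicyclo[3.1.0]hexan-3-yl]-N-methoxy-N-methylacetamide
Conditions: H2O2 (30% aq), NaOH (cat.), MeOH, −10 to 0 °C
Reagents that add atoms: hydrogen peroxide, OO
Why: In this nucleophilic (Weitz–Scheffer) epoxidation the hydroperoxide anion should add to C4 on the face anti to the adjacent C5 vinyl group, which places the new C4–O bond on the face opposite to the C1 methyl group as the target requires.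

Step 7
Reactants: 10 2-[(1R,2S,3S,5R)-2-ethenyl-3-methyl-4-oxo-1-(propan-2-yl)-6-oxabicyclo[3.1.0]hexan-3-yl]-N-methoxy-N-methylacetamide
Product: 11 2-[(1S,2S,3R)-2-ethenyl-3-hydroxy-1-methyl-5-oxo-3-(propan-2-yl)cyclopentyl]-N-methoxy-N-methylacetamide
Conditions: SmI2, THF/MeOH, −90 °C
Reagents that add atoms: none
Why: Single-electron reduction of the α,β-epoxy ketone by divalent samarium should cleave only the C3–O bond next to the carbonyl (reductive epoxy ketone opening) and give the β-hydroxy ketone with the C4 configuration untouched.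

Step 8
Reactants: 11 2-[(1S,2S,3R)-2-ethenyl-3-hydroxy-1-methyl-5-oxo-3-(propan-2-yl)cyclopentyl]-N-methoxy-N-methylacetamide
Product: 12 2-[(1S,2S,3R,5S)-2-ethenyl-3,5-dihydroxy-1-methyl-3-(propan-2-yl)cyclopentyl]-N-methoxy-N-methylacetamide
Conditions: Me4NBH(OAc)3, MeCN/AcOH, −30 °C
Reagents that add atoms: none
Why: In this hydroxyl-directed reduction of the Evans–Saksena type the C4 hydroxyl binds the borohydride and delivers hydride to the C2 ketone on its own face, which should give the trans-1,3-diol with the C2 hydroxyl cis to the C1 methyl group.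

Step 9
Reactants: 12 2-[(1S,2S,3R,5S)-2-ethenyl-3,5-dihydroxy-1-methyl-3-(propan-2-yl)cyclopentyl]-N-methoxy-N-methylacetamide
Product: 13 1-[(1S,2S,3R,5S)-2-ethenyl-3,5-dihydroxy-1-methyl-3-(propan-2-yl)cyclopentyl]-3-methylbut-3-en-2-one
Conditions: CH2=C(CH3)MgBr (excess), THF, −20 to 0 °C; aq NH4Cl
Reagents that add atoms: isopropenylmagnesium bromide, CC(=C)[Mg]Br
Why: In this Weinreb ketone synthesis the chelated tetrahedral intermediate should stop the addition at the ketone stage, while two further equivalents of the Grignard reagent are consumed by the two hydroxyl groups.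

Step 10
Reactants: 13 1-[(1S,2S,3R,5S)-2-ethenyl-3,5-dihydroxy-1-methyl-3-(propan-2-yl)cyclopentyl]-3-methylbut-3-en-2-one
Product: 14 (1S,2S,3S,4R)-3-ethenyl-4-hydroxy-2-methyl-2-(3-methyl-2-oxobut-3-en-1-yl)-4-(propan-2-yl)cyclopentyl acetate
Conditions: Ac2O, pyridine, DMAP (cat.), CH2Cl2, 0 °C to rt
Reagents that add atoms: acetic anhydride, CC(=O)OC(C)=O
Why: DMAP-catalysed acetylation should be selective for the secondary C2 hydroxyl because the tertiary C4 hydroxyl is far less reactive.

Step 11
Reactants: 14 (1S,2S,3S,4R)-3-ethenyl-4-hydroxy-2-methyl-2-(3-methyl-2-oxobut-3-en-1-yl)-4-(propan-2-yl)cyclopentyl acetate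
Product: 16 (1S,2S,3S,4R)-3-formyl-4-hydroxy-2-methyl-2-(3-methyl-2-oxobut-3-en-1-yl)-4-(propan-2-yl)cyclopentyl acetate, via secondary ozonide 15 (not isolated)
Conditions: O3 (1 equiv, indicator end point), CH2Cl2, −78 °C; then PPh3, −78 °C to rt
Reagents that add atoms: ozone, [O-][O+]=O
Why: Ozone reacts much faster with the electron-rich monosubstituted olefin than with the conjugated isopropenyl ketone, so that ozonolysis with reductive work-up should give the C6 aldehyde only.

Step 12
Reactants: 16 (1S,2S,3S,4R)-3-formyl-4-hydroxy-2-methyl-2-(3-methyl-2-oxobut-3-en-1-yl)-4-(propan-2-yl)cyclopentyl acetate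
Product: 17 (1S,2S,3R,4R)-4-hydroxy-3-[(1R)-1-hydroxyprop-2-en-1-yl]-2-methyl-2-(3-methyl-2-oxobut-3-en-1-yl)-4-(propan-2-yl)cyclopentyl acetate
Conditions: (CH2=CH)2Zn (from CH2=CHMgBr and ZnBr2), THF, −78 to −20 °C; aq NH4Cl
Reagents that add atoms: divinylzinc, C=C[Zn]C=C (made in the flask from vinylmagnesium bromide, C=C[Mg]Br, and ZnBr2)
Why: In this chelation-controlled organozinc addition the zinc alkoxide of the C4 hydroxyl and the aldehyde oxygen form a six-membered chelate trans-fused to the cyclopentane with the isopropyl group axial, so that the vinyl group should enter C6 from the opposite face and give the 6R carbinol, while the organozinc reagent leaves the enone and the acetate alone.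

Step 13
Reactants: 17 (1S,2S,3R,4R)-4-hydroxy-3-[(1R)-1-hydroxyprop-2-en-1-yl]-2-methyl-2-(3-methyl-2-oxobut-3-en-1-yl)-4-(propan-2-yl)cyclopentyl acetate; 18 4-(acetyloxy)benzoyl chloride
Product: 19 (1R)-1-[(1R,2S,3S,5R)-3-(acetyloxy)-5-hydroxy-2-methyl-2-(3-methyl-2-oxobut-3-en-1-yl)-5-(propan-2-yl)cyclopentyl]prop-2-en-1-yl 4-(acetyloxy)benzoate
Conditions: 18, pyridine, DMAP (cat.), CH2Cl2, 0 °C to rt
Reagents that add atoms: none
Why: Acylation of the secondary allylic C6 hydroxyl by the acid chloride (nucleophilic catalysis by DMAP) should proceed with retention at C6 and leave the tertiary C4 hydroxyl free.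

Step 14
Reactants: 19 (1R)-1-[(1R,2S,3S,5R)-3-(acetyloxy)-5-hydroxy-2-methyl-2-(3-methyl-2-oxobut-3-en-1-yl)-5-(propan-2-yl)cyclopentyl]prop-2-en-1-yl 4-(acetyloxy)benzoate
Product: 20 (1S,3R,3aR,4R,8aS)-1-(acetyloxy)-3-hydroxy-6,8a-dimethyl-7-oxo-3-(propan-2-yl)-1,2,3,3a,4,7,8,8a-octahydroazulen-4-yl 4-(acetyloxy)benzoate
Conditions: second-generation Grubbs catalyst RuCl2(=CHPh)(PCy3)(H2IMes) (10 mol%), 1,4-benzoquinone (cat.), toluene (0.005 M), 80 °C
Reagents that add atoms: none
Why: The ruthenium alkylidene should load onto the monosubstituted C7 olefin, add to the 1,1-disubstituted C8 olefin of the isopropenyl ketone in a [2+2] cycloaddition, and the metallacyclobutane then collapses with loss of ethene (ring-closing olefin metathesis). The closest known reaction type is the ring-closing metathesis of a vinyl carbinol derivative with an isopropenyl ketone to give a 2-methylcycloalk-2-enone. The seven-membered ring is closed by joining C7 and C8 of a 1,8-diene whose two arms are held trans on the adjacent ring carbons C1 and C5, which gives the trans-fused bicycle with a ring-enforced Z olefin. No stereocenter is formed, and C1, C2, C4, C5 and C6 are carried through unchanged. The step needs ring closure to win over intermolecular metathesis at the vinyl group, which the 1,2-trans preorganisation on the cyclopentane and high dilution should secure, and it needs the catalyst to start at C7 and not at the electron-poor C8 olefin, which the more accessible allylic ester vinyl group secures. Loss of ethene drives the closure to completion.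

Step 15
Reactants: 20 (1S,3R,3aR,4R,8aS)-1-(acetyloxy)-3-hydroxy-6,8a-dimethyl-7-oxo-3-(propan-2-yl)-1,2,3,3a,4,7,8,8a-octahydroazulen-4-yl 4-(acetyloxy)benzoate
Product: 21 (1S,3R,3aR,4R,8aS)-1-(acetyloxy)-3-hydroxy-6,8a-dimethyl-7-oxo-3-(propan-2-yl)-1,2,3,3a,4,7,8,8a-octahydroazulen-4-yl 4-hydroxybenzoate
Conditions: NH4OAc, MeOH/H2O, rt
Reagents that add atoms: none
Why: Aryl acetates undergo ammonium acetate-mediated methanolysis (selective transesterification) much faster than the secondary alkyl acetate at C2 or the benzoate ester at C6, so that only the phenol should be set free.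

Compound list
1 | (S)-4-(tert-butyldimethylsilyloxy)cyclopent-2-en-1-one | O=C1C=C[C@@H](O[Si](C)(C)C(C)(C)C)C1 | starting material
2 | (S)-4-(tert-butyldimethylsilyloxy)-2-iodocyclopent-2-en-1-one | O=C1C(I)=C[C@@H](O[Si](C)(C)C(C)(C)C)C1 | intermediate
3 | (S)-4-(tert-butyldimethylsilyloxy)-2-methylcyclopent-2-en-1-one | O=C1C(C)=C[C@@H](O[Si](C)(C)C(C)(C)C)C1 | intermediate
4 | 2-bromo-N-methoxy-N-methylacetamide | CON(C)C(=O)CBr | starting material
5 | bromomagnesium (3S,4S)-4-(tert-butyldimethylsilyloxy)-3-ethenyl-2-methylcyclopent-1-en-1-olate | Br[Mg]OC1=C(C)[C@H](C=C)[C@@H](O[Si](C)(C)C(C)(C)C)C1 | intermediate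
6 | 2-[(1S,2S,3S)-3-(tert-butyldimethylsilyloxy)-2-ethenyl-1-methyl-5-oxocyclopentyl]-N-methoxy-N-methylacetamide | O=C1C[C@H](O[Si](C)(C)C(C)(C)C)[C@@H](C=C)[C@]1(C)CC(=O)N(C)OC | intermediate
7 | 2-[(1S,2R)-2-ethenyl-1-methyl-5-oxocyclopent-3-en-1-yl]-N-methoxy-N-methylacetamide | O=C1C=C[C@@H](C=C)[C@]1(C)CC(=O)N(C)OC | intermediate
8 | 2-[(1S,4R,5R)-5-ethenyl-1-methyl-4-(propan-2-yl)-2-(trimethylsilyloxy)cyclopent-2-en-1-yl]-N-methoxy-N-methylacetamide | C[Si](C)(C)OC1=C[C@H](C(C)C)[C@@H](C=C)[C@]1(C)CC(=O)N(C)OC | intermediate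
9 | 2-[(1S,2R)-2-ethenyl-1-methyl-5-oxo-3-(propan-2-yl)cyclopent-3-en-1-yl]-N-methoxy-N-methylacetamide | O=C1C=C(C(C)C)[C@@H](C=C)[C@]1(C)CC(=O)N(C)OC | intermediate
10 | 2-[(1R,2S,3S,5R)-2-ethenyl-3-methyl-4-oxo-1-(propan-2-yl)-6-oxabicyclo[3.1.0]hexan-3-yl]-N-methoxy-N-methylacetamide | O=C1[C@@H]2O[C@]2(C(C)C)[C@@H](C=C)[C@]1(C)CC(=O)N(C)OC | intermediate
11 | 2-[(1S,2S,3R)-2-ethenyl-3-hydroxy-1-methyl-5-oxo-3-(propan-2-yl)cyclopentyl]-N-methoxy-N-methylacetamide | O=C1C[C@@](O)(C(C)C)[C@@H](C=C)[C@]1(C)CC(=O)N(C)OC | intermediate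
12 | 2-[(1S,2S,3R,5S)-2-ethenyl-3,5-dihydroxy-1-methyl-3-(propan-2-yl)cyclopentyl]-N-methoxy-N-methylacetamide | O[C@H]1C[C@@](O)(C(C)C)[C@@H](C=C)[C@]1(C)CC(=O)N(C)OC | intermediate
13 | 1-[(1S,2S,3R,5S)-2-ethenyl-3,5-dihydroxy-1-methyl-3-(propan-2-yl)cyclopentyl]-3-methylbut-3-en-2-one | O[C@H]1C[C@@](O)(C(C)C)[C@@H](C=C)[C@]1(C)CC(=O)C(C)=C | intermediate
14 | (1S,2S,3S,4R)-3-ethenyl-4-hydroxy-2-methyl-2-(3-methyl-2-oxobut-3-en-1-yl)-4-(propan-2-yl)cyclopentyl acetate | CC(=O)O[C@H]1C[C@@](O)(C(C)C)[C@@H](C=C)[C@]1(C)CC(=O)C(C)=C | intermediate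
15 | (1S,2S,3S,4R)-4-hydroxy-2-methyl-2-(3-methyl-2-oxobut-3-en-1-yl)-4-(propan-2-yl)-3-(1,2,4-trioxolan-3-yl)cyclopentyl acetate (secondary ozonide, both epimers at the trioxolane carbon) | CC(=O)O[C@H]1C[C@@](O)(C(C)C)[C@@H](C2OCOO2)[C@]1(C)CC(=O)C(C)=C | intermediate
16 | (1S,2S,3S,4R)-3-formyl-4-hydroxy-2-methyl-2-(3-methyl-2-oxobut-3-en-1-yl)-4-(propan-2-yl)cyclopentyl acetate | CC(=O)O[C@H]1C[C@@](O)(C(C)C)[C@@H](C=O)[C@]1(C)CC(=O)C(C)=C | intermediate
17 | (1S,2S,3R,4R)-4-hydroxy-3-[(1R)-1-hydroxyprop-2-en-1-yl]-2-methyl-2-(3-methyl-2-oxobut-3-en-1-yl)-4-(propan-2-yl)cyclopentyl acetate | CC(=O)O[C@H]1C[C@@](O)(C(C)C)[C@@H]([C@H](O)C=C)[C@]1(C)CC(=O)C(C)=C | intermediate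
18 | 4-(acetyloxy)benzoyl chloride | CC(=O)Oc1ccc(cc1)C(Cl)=O | starting material
19 | (1R)-1-[(1R,2S,3S,5R)-3-(acetyloxy)-5-hydroxy-2-methyl-2-(3-methyl-2-oxobut-3-en-1-yl)-5-(propan-2-yl)cyclopentyl]prop-2-en-1-yl 4-(acetyloxy)benzoate | CC(=O)O[C@H]1C[C@@](O)(C(C)C)[C@@H]([C@H](OC(=O)c2ccc(OC(C)=O)cc2)C=C)[C@]1(C)CC(=O)C(C)=C | intermediate
20 | (1S,3R,3aR,4R,8aS)-1-(acetyloxy)-3-hydroxy-6,8a-dimethyl-7-oxo-3-(propan-2-yl)-1,2,3,3a,4,7,8,8a-octahydroazulen-4-yl 4-(acetyloxy)benzoate | CC(=O)O[C@H]1C[C@@](O)(C(C)C)[C@H]2[C@H](OC(=O)c3ccc(OC(C)=O)cc3)C=C(C)C(=O)C[C@]12C | intermediate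
21 | (1S,3R,3aR,4R,8aS)-1-(acetyloxy)-3-hydroxy-6,8a-dimethyl-7-oxo-3-(propan-2-yl)-1,2,3,3a,4,7,8,8a-octahydroazulen-4-yl 4-hydroxybenzoate | CC(=O)O[C@H]1C[C@@](O)(C(C)C)[C@H]2[C@H](OC(=O)c3ccc(O)cc3)C=C(C)C(=O)C[C@]12C | target

Total step count: 15. Longest linear sequence: 15 steps (1 to 21).

Steps most likely to fail

Step 3. The hindered, tetrasubstituted magnesium enolate may be alkylated too slowly, so that proton transfer toward C3 with loss of silanolate, or O-alkylation, takes over. The fallback sets out from 3 and comes back at 6. The conjugate addition of the vinyl Grignard reagent is run in the presence of TMSCl, which should give the isolable trimethylsilyl enol ether F1. This is alkylated under Lewis acid conditions (ZnBr2, CH2Cl2) with 2-chloro-N-methoxy-N-methyl-2-(phenylsulfanyl)acetamide; the sulfur-stabilised cation needs no basic metal enolate and is known to attack tetrasubstituted silyl enol ethers, again anti to the vinyl group, to give the α-phenylsulfanyl amide F2. Radical desulfurisation (Bu3SnH, AIBN, toluene, 80 °C) should then give 6.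

Step 12. The facial selectivity at C6 may be poor if the chelate does not form, the reagent may attack the isopropenyl ketone, or the β-hydroxy aldehyde may undergo retro-aldol cleavage under the basic conditions. The fallback sets out from 16 and comes back at 17. It is a Nozaki–Hiyama–Kishi vinylation (vinyl bromide, CrCl2, NiCl2 (cat.), chiral oxazoline–sulfonamide ligand, THF, rt): the non-basic vinylchromium species adds only to aldehydes and the face of attack is set by the ligand instead of by the substrate. No compound outside the list arises on this way (none F0).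

Step 14. Ring closure onto the electron-poor 1,1-disubstituted olefin may be slow, so that cross-metathesis at the vinyl group or double-bond migration competes. The fallback sets out from 19 and comes back at 20, and closes the ring at the alcohol oxidation level. Luche reduction (NaBH4, CeCl3·7H2O, MeOH, −78 °C) should give the allylic alcohol F3 as a mixture of C9 epimers. Ring-closing metathesis of this more reactive, non-conjugated olefin with the same catalyst should give the cyclic allylic alcohol F4, and oxidation with Dess–Martin periodinane (CH2Cl2, rt) returns 20.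

Further compounds
F1 | step 3 | {[(3S,4S)-4-(tert-butyldimethylsilyloxy)-3-ethenyl-2-methylcyclopent-1-en-1-yl]oxy}trimethylsilane | C[Si](C)(C)OC1=C(C)[C@H](C=C)[C@@H](O[Si](C)(C)C(C)(C)C)C1
F2 | step 3 | 2-[(1S,2S,3S)-3-(tert-butyldimethylsilyloxy)-2-ethenyl-1-methyl-5-oxocyclopentyl]-N-methoxy-N-methyl-2-(phenylsulfanyl)acetamide (both epimers at the sulfur-bearing carbon) | O=C1C[C@H](O[Si](C)(C)C(C)(C)C)[C@@H](C=C)[C@]1(C)C(Sc2ccccc2)C(=O)N(C)OC
F0 | step 12 | none | none
F3 | step 14 | (1R)-1-[(1R,2S,3S,5R)-3-(acetyloxy)-5-hydroxy-2-(2-hydroxy-3-methylbut-3-en-1-yl)-2-methyl-5-(propan-2-yl)cyclopentyl]prop-2-en-1-yl 4-(acetyloxy)benzoate (both epimers at the new carbinol) | CC(=O)O[C@H]1C[C@@](O)(C(C)C)[C@@H]([C@H](OC(=O)c2ccc(OC(C)=O)cc2)C=C)[C@]1(C)CC(O)C(C)=C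
F4 | step 14 | (1S,3R,3aR,4R,8aS)-1-(acetyloxy)-3,7-dihydroxy-6,8a-dimethyl-3-(propan-2-yl)-1,2,3,3a,4,7,8,8a-octahydroazulen-4-yl 4-(acetyloxy)benzoate (both epimers at the ring carbinol) | CC(=O)O[C@H]1C[C@@](O)(C(C)C)[C@H]2[C@H](OC(=O)c3ccc(OC(C)=O)cc3)C=C(C)C(O)C[C@]12C
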